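**Retrosynthetic overview**
- The prenyl group is made last from an 8-allyl group by cross-metathesis, after the four methyl ethers have been cleaved; the allyl group is the acid-tolerant stand-in that is carried through the ring closure.
- The pyranone (ring C) is disconnected at C4–C4a: Friedel-Crafts acylation of a (Z)-3-aryloxy-3-arylacrylic acid, with O1–C2 already in place.
- Feature on which this rests: ring A is a phloroglucinol triether, and C4a is its only unsubstituted carbon ortho to O1, because the other ortho carbon (C8) carries the C3 side chain; C6' of ring B is meta to both of its methoxy groups.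
- The acid comes from oxa-Michael addition of 2-allyl-3,5-dimethoxyphenol (O-allylation and Claisen rearrangement of 3,5-dimethoxyphenol) to ethyl 3-(2,4-dimethoxyphenyl)propiolate (Sonogashira coupling), followed by saponification.
- Ring order: rings A and B are bought; ring C is the only ring formed (step 6).

Key step: step 6

Remark on the chemistry: the conjugate addition of step 4 may deliver some E enol ether beside the Z isomer. The Z isomer is drawn for 9 and 10 and both isomers would be carried on, since they converge in the acid medium of step 6.

**Step 1**
Reactants: 1 3,5-dimethoxyphenol; 2 allyl bromide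
Product: 3 1-(allyloxy)-3,5-dimethoxybenzene
Conditions: K2CO3, acetone, reflux
Reagents that add atoms: none
Why: Williamson ether synthesis, in which the phenoxide formed by K2CO3 in acetone is alkylated at oxygen by the reactive allylic bromide.

**Step 2**
Reactants: 3 1-(allyloxy)-3,5-dimethoxybenzene
Product: 5 2-allyl-3,5-dimethoxyphenol, via 6-allyl-3,5-dimethoxycyclohexa-2,4-dien-1-one 4 (not isolated)
Conditions: PhNEt2, 200 °C
Reagents that add atoms: none
Why: Aromatic Claisen rearrangement ([3,3]-sigmatropic shift) moves the allyl group to an ortho carbon, and because the two ortho positions of the symmetric ether are equivalent a single phenol should result after tautomerisation of dienone 4.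

**Step 3**
Reactants: 6 1-iodo-2,4-dimethoxybenzene; 7 ethyl propiolate
Product: 8 ethyl 3-(2,4-dimethoxyphenyl)prop-2-ynoate
Conditions: PdCl2(PPh3)2 (cat.), CuI (cat.), K2CO3, THF, 65 °C, excess 7
Reagents that add atoms: none
Why: Sonogashira coupling of an aryl iodide (fast oxidative addition to zerovalent palladium) with the terminal alkyne, run with an inorganic base in THF so that no amine is present to consume the propiolate by aza-Michael addition.

**Step 4**
Reactants: 5 2-allyl-3,5-dimethoxyphenol; 8 ethyl 3-(2,4-dimethoxyphenyl)prop-2-ynoate
Product: 9 ethyl (Z)-3-(2-allyl-3,5-dimethoxyphenoxy)-3-(2,4-dimethoxyphenyl)acrylate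
Conditions: K2CO3 (0.5 equiv), DMF, 90 °C
Reagents that add atoms: none
Why: Base-mediated oxa-Michael addition of a phenoxide to an arylpropiolate ester (the Ruhemann aryloxycinnamate synthesis), in which anti addition across the triple bond places the aryloxy group cis to the ester and so should give mainly the Z enol ether.

**Step 5**
Reactants: 9 ethyl (Z)-3-(2-allyl-3,5-dimethoxyphenoxy)-3-(2,4-dimethoxyphenyl)acrylate
Product: 10 (Z)-3-(2-allyl-3,5-dimethoxyphenoxy)-3-(2,4-dimethoxyphenyl)acrylic acid
Conditions: LiOH, THF/MeOH/H2O, rt; then 1 M HCl to pH 3–4, 0 °C
Reagents that add atoms: lithium hydroxide, [Li+].[OH-]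
Why: Saponification of an ethyl ester, in which hydroxide attacks the ester carbonyl faster than the hindered, donor-substituted beta carbon at room temperature, and the cold, mild acidification spares the enol ether.

**Step 6**
Reactants: 10 (Z)-3-(2-allyl-3,5-dimethoxyphenoxy)-3-(2,4-dimethoxyphenyl)acrylic acid
Product: 12 8-allyl-5,7,2',4'-tetramethoxyflavone [8-allyl-2-(2,4-dimethoxyphenyl)-5,7-dimethoxy-4H-chromen-4-one], via (Z)-3-(2-allyl-3,5-dimethoxyphenoxy)-3-(2,4-dimethoxyphenyl)acryloyl methanesulfonate 11 (not isolated)
Conditions: P2O5 in CH3SO3H (7.7 wt %, Eaton's reagent), 0 °C to rt, short reaction time; poured onto ice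
Reagents that add atoms: none
Why: P2O5 in CH3SO3H turns the acid into the acyl methanesulfonate 11 and its acylium ion, C6 of the aryloxy ring (the later C4a) attacks the acyl carbon in an intramolecular Friedel-Crafts acylation, and loss of the ring proton gives the 4-pyranone with O1–C2 already present. The closest known reaction type is the acid-mediated cyclisation of 3-aryloxy-3-arylacrylic acids to flavones (Ruhemann flavone synthesis). Ring C closes as a six-membered ring by C–C bond formation, exo with respect to the acyl C=O (6-exo-trig), and no stereocentre is formed. The step needs site selectivity between C4a of ring A and C6' of ring B (which would give an indenone): C4a is ortho to O1 and to the 5-OMe and para to the 7-OMe, and it is the only free ortho position because the other one carries the allyl group, whereas C6' is meta to both methoxy groups of ring B and would close a five-membered ring. Any E isomer should reach the reactive Z geometry in the medium by reversible protonation at the alpha carbon, which makes the C2–C3 bond of the acrylic acid a single bond for the time being. The allyl group should survive because the very nucleophilic triether ring allows low temperature and a short time, a monosubstituted alkene is protonated only slowly by CH3SO3H under these conditions, and 10 has no free phenol next to it.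

**Step 7**
Reactants: 12 8-allyl-5,7,2',4'-tetramethoxyflavone
Product: 13 8-allyl-5,7,2',4'-tetrahydroxyflavone
Conditions: BBr3 (8 equiv), CH2Cl2, −78 °C to rt; then ice-water, 0 °C
Reagents that add atoms: none
Why: Lewis-acid cleavage of aryl methyl ethers by BBr3 (bromide attacks the O-methyl carbon of the boron-complexed ether in an SN2 reaction), which is known to leave the monosubstituted double bond of allyl-substituted anisoles untouched when the quench is kept cold.

**Step 8**
Reactants: 13 8-allyl-5,7,2',4'-tetrahydroxyflavone
Product: 14 8-allyl-5,7,2',4'-tetraacetoxyflavone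
Conditions: Ac2O, pyridine, DMAP (cat.), rt to 50 °C
Reagents that add atoms: acetic anhydride, CC(=O)OC(C)=O
Why: DMAP-catalysed acylation of phenols, with gentle warming so that the hydrogen-bonded 5-OH is acetylated too, which makes the flavone soluble in CH2Cl2 and keeps free phenols away from the ruthenium carbene of the next step.

**Step 9**
Reactants: 14 8-allyl-5,7,2',4'-tetraacetoxyflavone
Product: 15 5,7,2',4'-tetraacetoxy-8-(3-methylbut-2-en-1-yl)flavone
Conditions: 2-methylbut-2-ene (large excess), second-generation Grubbs catalyst RuCl2(=CHPh)(PCy3)(H2IMes) (5 mol %), CH2Cl2, 40 °C, sealed tube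
Reagents that add atoms: 2-methylbut-2-ene, CC=C(C)C
Why: Olefin cross-metathesis of a terminal allylarene with excess 2-methylbut-2-ene is the standard conversion of allyl into prenyl, the excess partner suppressing homodimerisation and the trisubstituted product being inert to further metathesis.

**Step 10**
Reactants: 15 5,7,2',4'-tetraacetoxy-8-(3-methylbut-2-en-1-yl)flavone
Product: 16 5,7,2',4'-tetrahydroxy-8-(3-methylbut-2-en-1-yl)flavone (target)
Conditions: NH3 (7 M in MeOH), 0 °C to rt
Reagents that add atoms: none
Why: Ammonolysis of aryl acetates, which are cleaved by NH3 in MeOH at or below room temperature under basic conditions that cannot cyclise the prenyl group onto the 7-OH.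

**Compound list**
1 | 3,5-dimethoxyphenol | COc1cc(O)cc(OC)c1 | starting material
2 | allyl bromide | C=CCBr | starting material
3 | 1-(allyloxy)-3,5-dimethoxybenzene | C=CCOc1cc(OC)cc(OC)c1 | intermediate
4 | 6-allyl-3,5-dimethoxycyclohexa-2,4-dien-1-one (racemic, transient) | C=CCC1C(=O)C=C(OC)C=C1OC | intermediate (not isolated)
5 | 2-allyl-3,5-dimethoxyphenol | C=CCc1c(O)cc(OC)cc1OC | intermediate
6 | 1-iodo-2,4-dimethoxybenzene | COc1ccc(I)c(OC)c1 | starting material
7 | ethyl propiolate | C#CC(=O)OCC | starting material
8 | ethyl 3-(2,4-dimethoxyphenyl)prop-2-ynoate | CCOC(=O)C#Cc1ccc(OC)cc1OC | intermediate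
9 | ethyl (Z)-3-(2-allyl-3,5-dimethoxyphenoxy)-3-(2,4-dimethoxyphenyl)acrylate | CCOC(=O)/C=C(\Oc1cc(OC)cc(OC)c1CC=C)c1ccc(OC)cc1OC | intermediate
10 | (Z)-3-(2-allyl-3,5-dimethoxyphenoxy)-3-(2,4-dimethoxyphenyl)acrylic acid | OC(=O)/C=C(\Oc1cc(OC)cc(OC)c1CC=C)c1ccc(OC)cc1OC | intermediate
11 | (Z)-3-(2-allyl-3,5-dimethoxyphenoxy)-3-(2,4-dimethoxyphenyl)acryloyl methanesulfonate | CS(=O)(=O)OC(=O)/C=C(\Oc1cc(OC)cc(OC)c1CC=C)c1ccc(OC)cc1OC | intermediate (not isolated)
12 | 8-allyl-5,7,2',4'-tetramethoxyflavone | C=CCc1c(OC)cc(OC)c2c(=O)cc(-c3ccc(OC)cc3OC)oc12 | intermediate
13 | 8-allyl-5,7,2',4'-tetrahydroxyflavone | C=CCc1c(O)cc(O)c2c(=O)cc(-c3ccc(O)cc3O)oc12 | intermediate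
14 | 8-allyl-5,7,2',4'-tetraacetoxyflavone | C=CCc1c(OC(C)=O)cc(OC(C)=O)c2c(=O)cc(-c3ccc(OC(C)=O)cc3OC(C)=O)oc12 | intermediate
15 | 5,7,2',4'-tetraacetoxy-8-(3-methylbut-2-en-1-yl)flavone | CC(C)=CCc1c(OC(C)=O)cc(OC(C)=O)c2c(=O)cc(-c3ccc(OC(C)=O)cc3OC(C)=O)oc12 | intermediate
16 | 5,7,2',4'-tetrahydroxy-8-(3-methylbut-2-en-1-yl)flavone | CC(C)=CCc1c(O)cc(O)c2c(=O)cc(-c3ccc(O)cc3O)oc12 | target

**Step count**
Total: 10 steps. Longest linear sequence: 9 steps (1 → 3 → 5 → 9 → 10 → 12 → 13 → 14 → 15 → 16; steps 1, 2 and 4 to 10).

**Steps most likely to fail**

Step 6. The allyl double bond may be protonated in the sulfonic acid medium and the cation captured by the neighbouring ether oxygen or by sulfonate. The acid may also lose CO2 through its C-protonated oxocarbenium ion before it is acylated. The fallback sets out from 10 and replaces the protic dehydrating medium by an aprotic Lewis-acid Friedel-Crafts acylation of a preformed acid chloride. Acid 10 would be treated with 1-chloro-N,N,2-trimethylprop-1-en-1-amine in CH2Cl2 at 0 °C, which should give (Z)-3-(2-allyl-3,5-dimethoxyphenoxy)-3-(2,4-dimethoxyphenyl)acryloyl chloride F1 under neutral conditions. SnCl4 in CH2Cl2 at −40 to 0 °C should then close ring C through the acylium ion, whose ketene-like resonance form lets the E and Z geometries interconvert. The fallback comes back to the route at 12.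

Step 7. Cleavage of the four ethers may stop short of completion. The 7-OH, once set free, or HBr may add across the allyl double bond under the acidic conditions of reaction or quench. The fallback sets out from 12 and changes from electrophilic to nucleophilic ether cleavage: NaSEt in excess in DMF at 130–150 °C should demethylate by SN2 attack of thiolate on the methyl groups. All four methoxy groups are ortho or para to the C4 carbonyl, directly or through the C2–C3 double bond, so each aryloxide is a stabilised leaving group. The basic medium cannot protonate the alkene. No new compound is made on the way (F0), and the fallback comes back to the route at 13.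

Step 4. The conjugate addition may be too slow, because the beta carbon of 8 carries a donor-substituted aryl group with an ortho methoxy group and the phenoxide of 5 is ortho-substituted. Forcing it may bring oligomerisation of the alkynoate. The fallback sets out from 8 and forms the C–O bond by metal-catalysed coupling in place of addition to the alkyne. Hydroiodination of 8 with NaI in acetic acid at about 110 °C (anti addition) should give ethyl (Z)-3-(2,4-dimethoxyphenyl)-3-iodoacrylate F2. Coupling of F2 with phenol 5 under CuI, N,N-dimethylglycine and Cs2CO3 in dioxane at 90 °C (Ullmann-type vinyl ether synthesis, with retention of the alkene geometry) should give the enol ether. The fallback comes back to the route at 9.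

**Further compounds**
F1 | step 6 | (Z)-3-(2-allyl-3,5-dimethoxyphenoxy)-3-(2,4-dimethoxyphenyl)acryloyl chloride | ClC(=O)/C=C(\Oc1cc(OC)cc(OC)c1CC=C)c1ccc(OC)cc1OC
F0 | step 7 | none | none
F2 | step 4 | ethyl (Z)-3-(2,4-dimethoxyphenyl)-3-iodoacrylate | CCOC(=O)/C=C(\I)c1ccc(OC)cc1OC
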